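**Retrosynthetic overview**
- Last step: removal of three silyl ethers. Ring B is bought as 3,4,5-trihydroxybenzaldehyde.
- Ring A and the 22-membered ring are disconnected together: an aryl ethynyl ether on O-4 of ring B and a 3-alkylcyclobutenone at the far chain end (thermal vinylketene/ynol-ether benzannulation).
- The cyclobutenone comes from the chain bromide and 3-ethoxycyclobutenone; the ethynyl ether from a dichlorovinyl ether (trichloroethene).
- The (R)-carbinol comes from a catalytic enantioselective dialkylzinc addition to the ring-B aldehyde; the (E)-olefin from hydrozirconation of oct-1-en-7-yne and Pd coupling with 1,5-dibromopentane.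
- Ring order: ring B (purchased), then ring A and the macrocycle in one operation.

Assumption: TBS = tert-butyldimethylsilyl (TBSO = its ether); the target is read from the SMILES as (R) at the carbinol and (E) at the olefin; 3-ethoxycyclobut-2-en-1-one and Cp2Zr(H)Cl are taken as purchasable.

Step 1
Reactants: 1 6-bromohex-1-ene; 2 lithium acetylide–ethane-1,2-diamine complex
Product: 3 oct-1-en-7-yne
Conditions: DMSO, 10 → 25 °C, 2 h
Reagents that add atoms: none
Why: Acetylide alkylation (SN2 of lithium acetylide on a primary bromide in DMSO) is a standard route to terminal 1,ω-enynes; no stereocentre is involved.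

Step 2
Reactants: 3 oct-1-en-7-yne; 4 1,5-dibromopentane
Product: 6 (7E)-13-bromotrideca-1,7-diene, via alkenylzirconocene chloride 5 (not isolated)
Conditions: Cp2Zr(H)Cl (1.05 equiv), THF, rt; then 4 (3 equiv), Pd(acac)2 (2.5 mol %), LiBr (2 equiv), THF/NMP, 55 °C
Reagents that add atoms: none
Why: Schwartz hydrozirconation is selective for the terminal alkyne over the terminal alkene and adds syn with Zr at the terminus, and the Pd-catalysed Negishi-type alkenyl–alkyl cross-coupling with a primary bromide (dibromide in excess for mono-coupling) proceeds with retention, which fixes the E-olefin.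

Step 3
Reactants: 7 3,4,5-trihydroxybenzaldehyde; 8 trichloroethene
Product: 9 4-{[(E)-1,2-dichloroethenyl]oxy}-3,5-dihydroxybenzaldehyde
Conditions: K2CO3 (1.1 equiv), degassed DMF, 60 °C
Reagents that add atoms: none
Why: Greene-type dichlorovinylation: with one equivalent of base only the most acidic 4-OH (para to CHO) is ionised, and this phenoxide adds anti to dichloroacetylene formed in situ from trichloroethene to give the (E)-1,2-dichlorovinyl ether, in line with known 4-O-selective alkylations of this triol.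

Step 4
Reactants: 9 4-{[(E)-1,2-dichloroethenyl]oxy}-3,5-dihydroxybenzaldehyde
Product: 10 3,5-bis(TBSO)-4-{[(E)-1,2-dichloroethenyl]oxy}benzaldehyde
Conditions: TBSCl (2.4 equiv), imidazole (5 equiv), DMF, rt
Reagents that add atoms: tert-butyldimethylsilyl chloride (TBSCl), CC(C)(C)[Si](C)(C)Cl
Why: Standard phenol silylation (Corey conditions); the aldehyde and the dichlorovinyl ether are inert.

Step 5
Reactants: 6 (7E)-13-bromotrideca-1,7-diene (3 equiv); 10 3,5-bis(TBSO)-4-{[(E)-1,2-dichloroethenyl]oxy}benzaldehyde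
Product: 13 (1R,8E)-14-bromo-1-[3,5-bis(TBSO)-4-{[(E)-1,2-dichloroethenyl]oxy}phenyl]tetradec-8-en-1-ol, via alkyldiethylborane 11 (not isolated), via dialkylzinc 12 (not isolated)
Conditions: 6, Et2BH (from BH3·SMe2/Et3B), 0 °C → rt; Et2Zn, 0 °C, then vacuum; then 10, Ti(OiPr)4 (2 equiv), (1S,2S)-1,2-bis(trifluoromethanesulfonamido)cyclohexane (8 mol %), PhMe, −20 °C; 1 M HCl
Reagents that add atoms: none
Why: Knochel-type sequence of chemoselective hydroboration of the terminal alkene, boron–zinc exchange and Ti/bis-sulfonamide-catalysed enantioselective dialkylzinc addition to the aryl aldehyde, in which the (1S,2S)-ligand directs alkyl transfer to the Re face (as for benzaldehyde) and so sets the (R)-carbinol (expected ≥90 % ee; the (1R,2R)-ligand would give S).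

Step 6
Reactants: 13 (1R,8E)-14-bromo-1-[3,5-bis(TBSO)-4-{[(E)-1,2-dichloroethenyl]oxy}phenyl]tetradec-8-en-1-ol
Product: 14 (1R,8E)-14-bromo-1-(TBSO)-1-[3,5-bis(TBSO)-4-{[(E)-1,2-dichloroethenyl]oxy}phenyl]tetradec-8-ene
Conditions: TBSOTf (1.3 equiv), 2,6-lutidine, CH2Cl2, −78 → 0 °C
Reagents that add atoms: tert-butyldimethylsilyl trifluoromethanesulfonate (TBSOTf), CC(C)(C)[Si](C)(C)OS(=O)(=O)C(F)(F)F
Why: Silyl protection of the benzylic alcohol so that it survives the Grignard, n-BuLi and ketene chemistry; the stereocentre is not touched.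

Step 7
Reactants: 14 (1R,8E)-14-bromo-1-(TBSO)-1-[3,5-bis(TBSO)-4-{[(E)-1,2-dichloroethenyl]oxy}phenyl]tetradec-8-ene; 15 3-ethoxycyclobut-2-en-1-one
Product: 19 3-[(6E,14R)-14-(TBSO)-14-{3,5-bis(TBSO)-4-(ethynyloxy)phenyl}tetradec-6-en-1-yl]cyclobut-2-en-1-one, via alkylmagnesium bromide 16 (not isolated), via bromomagnesium cyclobutenolate 17 (not isolated), via lithium aryloxyacetylide 18 (not isolated)
Conditions: Mg, THF, 25–35 °C; 15 (1.0 equiv), THF, −78 °C; then n-BuLi (2.3 equiv), −78 → −40 °C; aq. NH4Cl; then 0.5 M HCl/THF, 0 °C, 10 min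
Reagents that add atoms: water, O
Why: Telescoped Stork–Danheiser enone transposition and Greene ynol-ether synthesis: Mg inserts into the primary bromide far faster than into the vinylic chlorides, the Grignard adds 1,2 to the vinylogous ester, the resulting alkoxide is inert while n-BuLi converts ArO–CCl=CHCl into ArO–C≡C–Li (HCl elimination then Cl/Li exchange), and brief dilute acid protonates the acetylide and hydrolyses the 3-ethoxycyclobutenol to the 3-alkylcyclobutenone before the hindered aryl ynol ether can hydrate.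

Step 8
Reactants: 19 3-[(6E,14R)-14-(TBSO)-14-{3,5-bis(TBSO)-4-(ethynyloxy)phenyl}tetradec-6-en-1-yl]cyclobut-2-en-1-one
Product: 24 tris-TBS derivative of the target (benzylic O and both ring-B O silylated; ring-A OH free; R; E), via vinylketene 20 (not isolated), via macrocyclic vinylcyclobutenone 21 (not isolated), via dienylketene 22 (not isolated), via cyclohexadienone 23 (not isolated)
Conditions: syringe-pump addition (12 h) to PhMe, 110 °C, final 0.5 mM; then 2 h
Reagents that add atoms: none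
Why: Proposed new method: a 22-membered-ring intramolecular Danheiser benzannulation, in which reversible thermal 4π opening of the cyclobutenone gives vinylketene 20 at low stationary concentration, regioselective ketene/ynol-ether [2+2] (alkyne CH carbon to the ketene carbonyl) closes the macrocycle as 21, and 4π opening to 22, 6π electrocyclisation to 23 and tautomerisation give the phenol with OH, OAr and alkyl 1,3,5, as in the known bimolecular cyclobutenone + alkoxyacetylene benzannulation to 5-alkylresorcinol monoethers; high dilution and return of unreacted ketene to the cyclobutenone disfavour oligomers, the remote unactivated E-alkene does not trap the ketene, and no stereocentre is involved.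

Step 9
Reactants: 24 tris-TBS derivative of the target
Product: 25 target
Conditions: TBAF (4 equiv), AcOH (4 equiv), THF, 0 °C → rt
Reagents that add atoms: none
Why: Buffered fluoride desilylation removes the two aryl and the benzylic silyl ethers without acid, so the electron-rich benzylic (R)-carbinol neither ionises nor racemises and the E-olefin is untouched.

**Compound list**
1 | 6-bromohex-1-ene | C=CCCCCBr | starting material
2 | lithium acetylide–ethane-1,2-diamine complex | [Li+].[C-]#C.NCCN | starting material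
3 | oct-1-en-7-yne | C=CCCCCC#C | intermediate
4 | 1,5-dibromopentane | BrCCCCCBr | starting material
5 | chlorido[(1E)-octa-1,7-dien-1-yl]zirconocene (not isolated) | C=CCCCC/C=C/[Zr](Cl)(C1C=CC=C1)C1C=CC=C1 | intermediate
6 | (7E)-13-bromotrideca-1,7-diene | C=CCCCC/C=C/CCCCCBr | intermediate
7 | 3,4,5-trihydroxybenzaldehyde | O=Cc1cc(O)c(O)c(O)c1 | starting material
8 | trichloroethene | ClC=C(Cl)Cl | starting material
9 | 4-{[(E)-1,2-dichloroethenyl]oxy}-3,5-dihydroxybenzaldehyde | O=Cc1cc(O)c(O/C(Cl)=C\Cl)c(O)c1 | intermediate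
10 | 3,5-bis(TBSO)-4-{[(E)-1,2-dichloroethenyl]oxy}benzaldehyde | O=Cc1cc(O[Si](C)(C)C(C)(C)C)c(O/C(Cl)=C\Cl)c(O[Si](C)(C)C(C)(C)C)c1 | intermediate
11 | diethyl[(7E)-13-bromotridec-7-en-1-yl]borane (not isolated) | CCB(CC)CCCCCC/C=C/CCCCCBr | intermediate
12 | bis[(7E)-13-bromotridec-7-en-1-yl]zinc (not isolated) | BrCCCCC/C=C/CCCCCC[Zn]CCCCCC/C=C/CCCCCBr | intermediate
13 | (1R,8E)-14-bromo-1-[3,5-bis(TBSO)-4-{[(E)-1,2-dichloroethenyl]oxy}phenyl]tetradec-8-en-1-ol | O[C@H](CCCCCC/C=C/CCCCCBr)c1cc(O[Si](C)(C)C(C)(C)C)c(O/C(Cl)=C\Cl)c(O[Si](C)(C)C(C)(C)C)c1 | intermediate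
14 | TBS ether of 13: (1R,8E)-14-bromo-1-(TBSO)-1-[3,5-bis(TBSO)-4-{[(E)-1,2-dichloroethenyl]oxy}phenyl]tetradec-8-ene | CC(C)(C)[Si](C)(C)O[C@H](CCCCCC/C=C/CCCCCBr)c1cc(O[Si](C)(C)C(C)(C)C)c(O/C(Cl)=C\Cl)c(O[Si](C)(C)C(C)(C)C)c1 | intermediate
15 | 3-ethoxycyclobut-2-en-1-one | CCOC1=CC(=O)C1 | starting material
16 | Grignard reagent of 14, C–Br replaced by C–MgBr (not isolated) | CC(C)(C)[Si](C)(C)O[C@H](CCCCCC/C=C/CCCCC[Mg]Br)c1cc(O[Si](C)(C)C(C)(C)C)c(O/C(Cl)=C\Cl)c(O[Si](C)(C)C(C)(C)C)c1 | intermediate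
17 | bromomagnesium 1-alkyl-3-ethoxycyclobut-2-en-1-olate, 1,2-adduct of 16 to 15, epimers at the new carbinol carbon (not isolated) | CC(C)(C)[Si](C)(C)O[C@H](CCCCCC/C=C/CCCCCC1(O[Mg]Br)C=C(OCC)C1)c1cc(O[Si](C)(C)C(C)(C)C)c(O/C(Cl)=C\Cl)c(O[Si](C)(C)C(C)(C)C)c1 | intermediate
18 | lithium aryloxyacetylide of 17 (not isolated) | CC(C)(C)[Si](C)(C)O[C@H](CCCCCC/C=C/CCCCCC1(O[Mg]Br)C=C(OCC)C1)c1cc(O[Si](C)(C)C(C)(C)C)c(OC#C[Li])c(O[Si](C)(C)C(C)(C)C)c1 | intermediate
19 | 3-[(6E,14R)-14-(TBSO)-14-{3,5-bis(TBSO)-4-(ethynyloxy)phenyl}tetradec-6-en-1-yl]cyclobut-2-en-1-one | CC(C)(C)[Si](C)(C)O[C@H](CCCCCC/C=C/CCCCCC1=CC(=O)C1)c1cc(O[Si](C)(C)C(C)(C)C)c(OC#C)c(O[Si](C)(C)C(C)(C)C)c1 | intermediate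
20 | vinylketene from ring opening of 19: chain–C(=CH2)–CH=C=O (not isolated) | CC(C)(C)[Si](C)(C)O[C@H](CCCCCC/C=C/CCCCCC(=C)C=C=O)c1cc(O[Si](C)(C)C(C)(C)C)c(OC#C)c(O[Si](C)(C)C(C)(C)C)c1 | intermediate
21 | macrocyclic 3-aryloxy-4-(alk-1-en-2-yl)cyclobut-2-en-1-one, the [2+2] adduct, epimers at the ring CH (not isolated) | CC(C)(C)[Si](C)(C)O[C@@H]1CCCCCC/C=C/CCCCCC(=C)C2C(=O)C=C2Oc2c(O[Si](C)(C)C(C)(C)C)cc1cc2O[Si](C)(C)C(C)(C)C | intermediate
22 | macrocyclic dienylketene O=C=CH–C(OAr)=CH–C(R)=CH2 (not isolated) | CC(C)(C)[Si](C)(C)O[C@@H]1CCCCCC/C=C/CCCCCC(=C)/C=C(/Oc2c(O[Si](C)(C)C(C)(C)C)cc1cc2O[Si](C)(C)C(C)(C)C)C=C=O | intermediate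
23 | macrocyclic 3-aryloxy-5-alkylcyclohexa-2,4-dien-1-one, keto tautomer of 24 (not isolated) | CC(C)(C)[Si](C)(C)O[C@@H]1CCCCCC/C=C/CCCCCC2=CC(Oc3c(O[Si](C)(C)C(C)(C)C)cc1cc3O[Si](C)(C)C(C)(C)C)=CC(=O)C2 | intermediate
24 | tris-TBS derivative of the target: 22-membered macrocycle; ring A = 5-alkyl-3-aryloxyphenol with free OH; ring B = 2,6-bis(TBSO)phenyl ether carrying para the (R)-CH(OTBS); chain (CH2)6–(E)-CH=CH–(CH2)5 from the carbinol to ring A | CC(C)(C)[Si](C)(C)O[C@@H]1CCCCCC/C=C/CCCCCc2cc(O)cc(c2)Oc2c(O[Si](C)(C)C(C)(C)C)cc1cc2O[Si](C)(C)C(C)(C)C | intermediate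
25 | target, (R)-carbinol, (E)-olefin | Oc1cc2cc(c1)Oc1c(O)cc(cc1O)[C@H](O)CCCCCC/C=C/CCCCC2 | target

**Step count**
Total: 9 steps. Longest linear sequence: 7 steps (1, 2, 5, 6, 7, 8, 9 from 6-bromohex-1-ene; equally 3, 4, 5–9 from 3,4,5-trihydroxybenzaldehyde).

**Three steps most likely to fail, with fallbacks**

Step 8 (the macrocyclic benzannulation; risks are oligomerisation and thermal loss of the terminal aryl ynol ether). The fallback sets out from 10 (using 15 again) and returns at 24. It separates the two ring closures: ring A is made bimolecularly and the large ring is closed by olefin metathesis. Aldehyde 10 is alkylated as in step 5, but with the zinc reagent from mono-hydroboration of octa-1,7-diene (diene in excess), to give (1R)-1-[3,5-bis(TBSO)-4-{[(E)-1,2-dichloroethenyl]oxy}phenyl]non-8-en-1-ol F1. Silylation (TBSOTf, 2,6-lutidine) gives (1R)-1-(TBSO)-1-[3,5-bis(TBSO)-4-{[(E)-1,2-dichloroethenyl]oxy}phenyl]non-8-ene F2. n-BuLi (2.3 equiv, THF, −78 → −40 °C; NH4Cl) converts it into (1R)-1-(TBSO)-1-[3,5-bis(TBSO)-4-(ethynyloxy)phenyl]non-8-ene F3; no acid is needed here. Separately, the Grignard reagent of 7-bromohept-1-ene is added to 15 and the adduct is hydrolysed with dilute HCl to 3-(hept-6-en-1-yl)cyclobut-2-en-1-one F4. Heating F4 with F3 (1.5 equiv) in toluene (0.3 M, 80 → 110 °C) is the ordinary bimolecular benzannulation and gives 3-{2,6-bis(TBSO)-4-[(1R)-1-(TBSO)non-8-en-1-yl]phenoxy}-5-(hept-6-en-1-yl)phenol F5. Ring-closing metathesis (Grubbs second-generation catalyst, CH2Cl2, 1 mM, 40 °C) closes the 22-membered ring to 24 with loss of ethene. This closure is not stereospecific: the E isomer is expected to predominate under thermodynamic control and the Z isomer is removed on AgNO3-impregnated silica. Step 9 follows.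

Step 7 (telescoped Grignard addition, ynol-ether formation and acid unmasking; risks are hydration of the ynol ether and incomplete transposition). The fallback sets out from 14 and returns at 20, the ketene inside step 8, and hence at 24. It avoids the cyclobutenone and makes the same vinylketene by dehydrochlorination of a β,γ-unsaturated acid chloride. Grignard reagent 16 (from 14 and Mg) opens diketene at its vinylic C–O bond under NiCl2 catalysis (THF, −20 °C → rt) to give (9E,17R)-17-(TBSO)-17-[3,5-bis(TBSO)-4-{[(E)-1,2-dichloroethenyl]oxy}phenyl]-3-methylideneheptadec-9-enoic acid F6. n-BuLi (3.3 equiv, −78 → −40 °C; citric acid work-up) converts the dichlorovinyl ether of the lithium carboxylate into the ethynyl ether, (9E,17R)-17-(TBSO)-17-[3,5-bis(TBSO)-4-(ethynyloxy)phenyl]-3-methylideneheptadec-9-enoic acid F7. 1-Chloro-N,N,2-trimethylprop-1-en-1-amine (CH2Cl2, 0 °C, neutral) gives the corresponding acid chloride F8. F8 is added by syringe pump to Et3N in toluene at 80 °C (final 0.5 mM); α-dehydrochlorination gives 20, and the cascade of step 8 carries it to 24.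

Step 3 (regioselective 4-O-dichlorovinylation of the free triol; risks are O-3 attack and slow reaction of the weakly basic 4-phenoxide). The fallback sets out from 7 and returns at 10, replacing steps 3 and 4. All three phenols are silylated (TBSCl, imidazole, DMF) to 3,4,5-tris(TBSO)benzaldehyde F9. The silyl ether para to the aldehyde (best phenoxide leaving group) is cleaved selectively (Cs2CO3 0.5 equiv, DMF/H2O 10:1, 0 °C) to 4-hydroxy-3,5-bis(TBSO)benzaldehyde F10. Its potassium salt (KH, THF) with trichloroethene 8 at rt gives 10.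

Further compounds
F1 | step 8 | (1R)-1-[3,5-bis(TBSO)-4-{[(E)-1,2-dichloroethenyl]oxy}phenyl]non-8-en-1-ol | O[C@H](CCCCCCC=C)c1cc(O[Si](C)(C)C(C)(C)C)c(O/C(Cl)=C\Cl)c(O[Si](C)(C)C(C)(C)C)c1
F2 | step 8 | (1R)-1-(TBSO)-1-[3,5-bis(TBSO)-4-{[(E)-1,2-dichloroethenyl]oxy}phenyl]non-8-ene | CC(C)(C)[Si](C)(C)O[C@H](CCCCCCC=C)c1cc(O[Si](C)(C)C(C)(C)C)c(O/C(Cl)=C\Cl)c(O[Si](C)(C)C(C)(C)C)c1
F3 | step 8 | (1R)-1-(TBSO)-1-[3,5-bis(TBSO)-4-(ethynyloxy)phenyl]non-8-ene | CC(C)(C)[Si](C)(C)O[C@H](CCCCCCC=C)c1cc(O[Si](C)(C)C(C)(C)C)c(OC#C)c(O[Si](C)(C)C(C)(C)C)c1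
F4 | step 8 | 3-(hept-6-en-1-yl)cyclobut-2-en-1-one | C=CCCCCCC1=CC(=O)C1
F5 | step 8 | 3-{2,6-bis(TBSO)-4-[(1R)-1-(TBSO)non-8-en-1-yl]phenoxy}-5-(hept-6-en-1-yl)phenol | CC(C)(C)[Si](C)(C)O[C@H](CCCCCCC=C)c1cc(O[Si](C)(C)C(C)(C)C)c(Oc2cc(O)cc(CCCCCC=C)c2)c(O[Si](C)(C)C(C)(C)C)c1
F6 | step 7 | (9E,17R)-17-(TBSO)-17-[3,5-bis(TBSO)-4-{[(E)-1,2-dichloroethenyl]oxy}phenyl]-3-methylideneheptadec-9-enoic acid | CC(C)(C)[Si](C)(C)O[C@H](CCCCCC/C=C/CCCCCC(=C)CC(=O)O)c1cc(O[Si](C)(C)C(C)(C)C)c(O/C(Cl)=C\Cl)c(O[Si](C)(C)C(C)(C)C)c1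
F7 | step 7 | (9E,17R)-17-(TBSO)-17-[3,5-bis(TBSO)-4-(ethynyloxy)phenyl]-3-methylideneheptadec-9-enoic acid | CC(C)(C)[Si](C)(C)O[C@H](CCCCCC/C=C/CCCCCC(=C)CC(=O)O)c1cc(O[Si](C)(C)C(C)(C)C)c(OC#C)c(O[Si](C)(C)C(C)(C)C)c1
F8 | step 7 | (9E,17R)-17-(TBSO)-17-[3,5-bis(TBSO)-4-(ethynyloxy)phenyl]-3-methylideneheptadec-9-enoyl chloride | CC(C)(C)[Si](C)(C)O[C@H](CCCCCC/C=C/CCCCCC(=C)CC(=O)Cl)c1cc(O[Si](C)(C)C(C)(C)C)c(OC#C)c(O[Si](C)(C)C(C)(C)C)c1
F9 | step 3 | 3,4,5-tris(TBSO)benzaldehyde | O=Cc1cc(O[Si](C)(C)C(C)(C)C)c(O[Si](C)(C)C(C)(C)C)c(O[Si](C)(C)C(C)(C)C)c1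
F10 | step 3 | 4-hydroxy-3,5-bis(TBSO)benzaldehyde | O=Cc1cc(O[Si](C)(C)C(C)(C)C)c(O)c(O[Si](C)(C)C(C)(C)C)c1
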